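**Assumption:** ring positions are numbered as in eremophilane (C1–C10 decalin, methyls on C4 and C5, isopropenyl on C7) and α/β refer to the usual drawing with the C5 methyl β. The target is then the trans-fused (10αH) 4β,5β-dimethyl-7α-isopropenyl-8-ketone with 3α-angelate and 9α-(E)-3-methylpent-2-enoate, i.e. (3R,4R,5R,7S,9S,10R), with every substituent except the angular methyl equatorial.

## Retrosynthetic overview

1. The C7–isopropenyl bond is made last (Pd coupling of a C7 tin enolate with 2-bromopropene). Both esters go in before it: the C3 angelate by Yamaguchi acylation, the C9 ester by acyloxylation of a regiodefined enol silane.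
2. The trans-decalin with the 3α-oxygen and the Δ8 enol silane comes in one dissolving-metal step from bicyclic enedione 8.
3. Ring A of 8 (six-membered, C4 methyl, C3 ketone) comes from a 1-vinylcyclopentanol by a ring-expanding semipinacol 1,2-shift of the quaternary carbon (five to six).
4. The vinyl carbinol comes from (S)-Hajos–Parrish ketone and vinylmagnesium bromide; the ketone comes from 2-methylcyclopentane-1,3-dione and methyl vinyl ketone (the proline aldol sets C5).
5. Ring order: cyclopentane (bought), then ring B by annulation, then ring A by expansion of the cyclopentane.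

## Route

Step 1
Reactants: 1 2-methylcyclopentane-1,3-dione; 2 methyl vinyl ketone
Product: 3 2-methyl-2-(3-oxobutyl)cyclopentane-1,3-dione
Conditions: H2O, AcOH (cat.), 75 °C
Reagents that add atoms: none
Why: Michael addition of the enolised 1,3-dione to the enone gives the C-alkylated triketone; no stereocentre is formed.

Step 2
Reactants: 3 2-methyl-2-(3-oxobutyl)cyclopentane-1,3-dione
Product: 5 (S)-Hajos–Parrish ketone, via Hajos ketol 4 (not isolated)
Conditions: (S)-proline (3 mol %), DMF, 16 °C; then H2SO4 (cat.), 95 °C; recrystallise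
Reagents that add atoms: none
Why: Hajos–Parrish–Eder–Sauer–Wiechert reaction: the proline enamine of the side-chain ketone attacks one of the two enantiotopic ring carbonyls through the acid-directed chair transition state, which sets the quaternary carbon as S (the later C5), acid then dehydrates ketol 4 to the enone, and recrystallisation brings 5 to >99% ee.

Step 3
Reactants: 5 (S)-Hajos–Parrish ketone; 6 vinylmagnesium bromide
Product: 7 (1R,7aS)-1-ethenyl-1-hydroxy-7a-methyl-1,2,3,6,7,7a-hexahydro-5H-inden-5-one
Conditions: LaCl3·2LiCl (30 mol %), THF, −78 °C; then H2O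
Reagents that add atoms: none
Why: Lanthanide-promoted Grignard 1,2-addition goes to the non-conjugated, more electrophilic cyclopentanone carbonyl rather than the enone carbonyl and from the face anti to the angular methyl, which gives the 1β-hydroxy-1α-vinyl carbinol whose configuration steers the next step.

Step 4
Reactants: 7 (1R,7aS)-1-ethenyl-1-hydroxy-7a-methyl-1,2,3,6,7,7a-hexahydro-5H-inden-5-one
Product: 8 (4aR,5R)-4a,5-dimethyl-4,4a,7,8-tetrahydronaphthalene-2,6(3H,5H)-dione
Conditions: Co(II) salen (N,N'-bis(3,5-di-tert-butylsalicylidene)-1,1,2,2-tetramethylethylenediamine complex, 5 mol %), N-fluoro-2,4,6-trimethylpyridinium triflate (1.3 equiv), PhSiH3 (1.3 equiv), acetone, 0 °C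
Reagents that add atoms: none
Why: Proposed new method: Co–H hydrogen-atom transfer to the terminal vinyl carbon gives a secondary radical next to the carbinol, the radical is captured and oxidised to an alkyl–Co(IV) cation equivalent, and the more substituted ring bond (the quaternary carbon) migrates to it in a semipinacol 1,2-shift that expands the cyclopentanol to the cyclohexanone, forms the C4–C5 bond and sets C4 because the new methyl sits outward in the migration transition state (4β, cis to the C5 methyl), while the electron-poor trisubstituted enone reacts far more slowly in MHAT; the closest known chemistry is the Co(salen)/N-fluoropyridinium/silane radical-polar crossover hydrofunctionalisation and semipinacol rearrangement of tertiary allylic alcohols with 1,1-disubstituted alkenes, which to my knowledge has not been shown for a monosubstituted vinyl carbinol on a strain-neutral cyclopentanol.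

Step 5
Reactants: 8 (4aR,5R)-4a,5-dimethyl-4,4a,7,8-tetrahydronaphthalene-2,6(3H,5H)-dione
Product: 10 3α,8-bis(trimethylsilyloxy)-4β,5β-dimethyl-10αH-octal-8-ene, via dilithium alkoxide-enolate 9 (not isolated)
Conditions: Li (6 equiv), NH3(l)/THF, t-BuOH (2 equiv), −78 → −33 °C; isoprene; evaporate NH3; then TMSCl, Et3N, THF, −78 → 0 °C
Reagents that add atoms: chlorotrimethylsilane C[Si](C)(C)Cl
Why: Dissolving-metal (Birch-type) reduction: the enone gives the trans-fused lithium enolate by axial protonation at C10 (10αH), the C3 ketone is reduced under thermodynamic control to the equatorial 3α-alkoxide without prior enolisation (C4 is kept), and Stork reductive silylation stores the enolate regiochemistry as the Δ8 enol silane while capping the C3 oxygen.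

Step 6
Reactants: 10 3α,8-bis(trimethylsilyloxy)-4β,5β-dimethyl-10αH-octal-8-ene; 11 (E)-3-methylpent-2-enoic acid
Product: 13 3α-hydroxy-9α-[(E)-3-methylpent-2-enoyloxy]-4β,5β-dimethyl-10αH-decalin-8-one, via 3-O-silyl ester 12 (not isolated)
Conditions: 11 (2.2 equiv), Ag2O (1.1 equiv), MeCN, 20 °C, evaporate (silver salt); I2 (1.05 equiv), CH2Cl2, −20 °C; add 10, −20 → 20 °C; then Et3N·3HF; Et3N (cat.), 20 °C
Reagents that add atoms: none
Why: Rubottom-type silver carboxylate–iodine (Prévost-like) acyloxylation of the regiodefined enol silane puts the ester on C9 only, fluoride releases the ketone and the C3 hydroxyl, and amine equilibration through the enol leaves the ester in the equatorial 9α position, the only one free of a 1,3-diaxial clash with the C5 methyl.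

Step 7
Reactants: 13 3α-hydroxy-9α-[(E)-3-methylpent-2-enoyloxy]-4β,5β-dimethyl-10αH-decalin-8-one; 14 angelic acid
Product: 15 3α-angeloyloxy-9α-[(E)-3-methylpent-2-enoyloxy]-4β,5β-dimethyl-10αH-decalin-8-one
Conditions: 14, 2,4,6-trichlorobenzoyl chloride, Et3N, toluene, 20 °C; then 13, 80 °C (no DMAP)
Reagents that add atoms: none
Why: Yamaguchi esterification through the mixed 2,4,6-trichlorobenzoic anhydride acylates the equatorial C3 hydroxyl with retention, and leaving out DMAP keeps the angelate Z (no isomerisation to the tiglate).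

Step 8
Reactants: 15 3α-angeloyloxy-9α-[(E)-3-methylpent-2-enoyloxy]-4β,5β-dimethyl-10αH-decalin-8-one; 16 2-bromopropene
Product: 19 3α-angeloyloxy-9α-[(E)-3-methylpent-2-enoyloxy]-10αH-eremophil-11-en-8-one (CNP0301161.1), via silyl enol ether 17 (not isolated), via tributylstannyl enolate 18 (not isolated)
Conditions: LiHMDS (1.1 equiv), TMSCl (internal quench), THF, −78 °C; evaporate; then Bu3SnF (1.2 equiv), Pd2(dba)3 (2.5 mol %), P(t-Bu)3 (6 mol %), 16 (3 equiv), toluene, 70 °C (sealed)
Reagents that add atoms: none
Why: Kinetic deprotonation with in-situ silylation takes the C7 methylene (the internal quench prevents acyl migration), and the Kuwajima–Urabe/Kosugi–Migita palladium coupling of the derived tin enolate with the alkenyl bromide forms the C7–C11 bond without base on the α-face anti to the angular methyl (equatorial 7α-isopropenyl), so the β,γ-unsaturated ketone is neither epimerised nor moved into conjugation.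

## Compound list

1 | 2-methylcyclopentane-1,3-dione | CC1C(=O)CCC1=O | starting material
2 | methyl vinyl ketone | C=CC(C)=O | starting material
3 | 2-methyl-2-(3-oxobutyl)cyclopentane-1,3-dione | CC(=O)CCC1(C)C(=O)CCC1=O | intermediate
4 | (3aS,7aS)-3a-hydroxy-7a-methylhexahydro-1H-indene-1,5(4H)-dione (Hajos ketol, not isolated) | C1C[C@]2(C)C(=O)CC[C@]2(O)CC1=O | intermediate
5 | (S)-7a-methyl-2,3,7,7a-tetrahydro-1H-indene-1,5(6H)-dione ((S)-Hajos–Parrish ketone) | C1C[C@]2(C)C(=O)CCC2=CC1=O | intermediate
6 | vinylmagnesium bromide | C=C[Mg]Br | starting material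
7 | (1R,7aS)-1-ethenyl-1-hydroxy-7a-methyl-1,2,3,6,7,7a-hexahydro-5H-inden-5-one (hydroxyl cis to the angular methyl) | C1C[C@]2(C)[C@](O)(C=C)CCC2=CC1=O | intermediate
8 | (4aR,5R)-4a,5-dimethyl-4,4a,7,8-tetrahydronaphthalene-2,6(3H,5H)-dione (cis-dimethyl; 3,8-dione with Δ9(10) in eremophilane numbering) | C1C[C@]2(C)[C@@H](C)C(=O)CCC2=CC1=O | intermediate
9 | dilithium 3α-alkoxide Δ8-enolate of 3α-hydroxy-4β,5β-dimethyl-10αH-decalin-8-one (not isolated) | C1C[C@]2(C)[C@@H](C)[C@H]([O-])CC[C@H]2C=C1[O-].[Li+].[Li+] | intermediate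
10 | 3α,8-bis(trimethylsilyloxy)-4β,5β-dimethyl-10αH-octal-8-ene (trans-fused) | C1C[C@]2(C)[C@@H](C)[C@H](O[Si](C)(C)C)CC[C@H]2C=C1O[Si](C)(C)C | intermediate
11 | (E)-3-methylpent-2-enoic acid | OC(=O)/C=C(\C)CC | starting material
12 | 9α-[(E)-3-methylpent-2-enoyloxy]-3α-(trimethylsilyloxy)-4β,5β-dimethyl-10αH-decalin-8-one (not isolated) | C1C[C@]2(C)[C@@H](C)[C@H](O[Si](C)(C)C)CC[C@H]2[C@H](OC(=O)/C=C(\C)CC)C1=O | intermediate
13 | 3α-hydroxy-9α-[(E)-3-methylpent-2-enoyloxy]-4β,5β-dimethyl-10αH-decalin-8-one | C1C[C@]2(C)[C@@H](C)[C@H](O)CC[C@H]2[C@H](OC(=O)/C=C(\C)CC)C1=O | intermediate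
14 | angelic acid ((Z)-2-methylbut-2-enoic acid) | OC(=O)/C(C)=C\C | starting material
15 | 3α-angeloyloxy-9α-[(E)-3-methylpent-2-enoyloxy]-4β,5β-dimethyl-10αH-decalin-8-one | C1C[C@]2(C)[C@@H](C)[C@H](OC(=O)/C(C)=C\C)CC[C@H]2[C@H](OC(=O)/C=C(\C)CC)C1=O | intermediate
16 | 2-bromopropene | C=C(C)Br | starting material
17 | 8-trimethylsilyl Δ7-enol ether of 15 (not isolated) | C1[C@]2(C)[C@@H](C)[C@H](OC(=O)/C(C)=C\C)CC[C@H]2[C@H](OC(=O)/C=C(\C)CC)C(O[Si](C)(C)C)=C1 | intermediate
18 | 8-tributylstannyl Δ7-enolate of 15 (not isolated) | C1[C@]2(C)[C@@H](C)[C@H](OC(=O)/C(C)=C\C)CC[C@H]2[C@H](OC(=O)/C=C(\C)CC)C(O[Sn](CCCC)(CCCC)CCCC)=C1 | intermediate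
19 | (3R,4R,5R,7S,9S,10R)-3α-angeloyloxy-9α-[(E)-3-methylpent-2-enoyloxy]-10αH-eremophil-11-en-8-one (CNP0301161.1) | C=C(C)[C@@H]1C[C@]2(C)[C@@H](C)[C@H](OC(=O)/C(C)=C\C)CC[C@H]2[C@H](OC(=O)/C=C(\C)CC)C1=O | target

## Count and risks

Total step count: 8. Longest linear sequence: 8.

Three steps most likely to fail:

**Step 4 (the proposed new ring expansion).** Closure of the alkyl–Co(IV) species to an epoxide, or migration of C2 instead of the quaternary carbon, could take over. The fallback uses known chemistry, sets out from 5 and comes back at 8. 1-(Methylseleno)ethyllithium (from 1,1-bis(methylseleno)ethane and n-BuLi, THF, −78 °C) is added to the saturated ketone of 5 to give the β-hydroxy selenide (1S,7aS)-1-hydroxy-7a-methyl-1-[1-(methylseleno)ethyl]-1,2,3,6,7,7a-hexahydro-5H-inden-5-one F1. Silver tetrafluoroborate on alumina in CH2Cl2 (Krief ring enlargement) then ionises the C–Se bond with migration of the more substituted ring carbon to give 8. This replaces the radical-polar crossover by a two-electron semipinacol.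

**Step 6 (acyloxylation at C9).** The hindered enol silane may give the α-iodo ketone or the enone instead of the ester, or the acyl group may wander during equilibration. The fallback sets out from 10 and comes back at 15. Rubottom oxidation (mCPBA, NaHCO3, CH2Cl2, −15 °C; attack on the α-face) gives 3α,9α-bis(trimethylsilyloxy)-4β,5β-dimethyl-10αH-decalin-8-one F2. HF·pyridine frees 3α,9α-dihydroxy-4β,5β-dimethyl-10αH-decalin-8-one F3. One equivalent of the angelic mixed anhydride (Yamaguchi) acylates the C3 hydroxyl ahead of the hydrogen-bonded, deactivated α-ketol hydroxyl to give 3α-angeloyloxy-9α-hydroxy-4β,5β-dimethyl-10αH-decalin-8-one F4. DCC/DMAP esterification of the C9 hydroxyl with 11 then gives 15. The C9 oxygen now comes from the peracid and the order of the two esters is reversed.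

**Step 8 (isopropenylation at C7).** Enolisation toward C9, slow transmetalation of the hindered tin enolate or β-hydride loss could defeat the coupling. The fallback sets out from 15 by way of isolated 17 and comes back at 19. Mukaiyama aldol of 17 with acetone (TiCl4, CH2Cl2, −78 °C) gives 3α-angeloyloxy-7α-(2-hydroxypropan-2-yl)-9α-[(E)-3-methylpent-2-enoyloxy]-4β,5β-dimethyl-10αH-decalin-8-one F5. Dehydration with SOCl2/pyridine at −30 °C (E2 toward the methyl groups) gives 19, which is separated by chromatography from the conjugated isopropylidene isomer. The C–C bond is then made by an aldol and the alkene by elimination.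

## Further compounds

F1 | step 4 | (1S,7aS)-1-hydroxy-7a-methyl-1-[1-(methylseleno)ethyl]-1,2,3,6,7,7a-hexahydro-5H-inden-5-one (epimers at the selenium-bearing carbon) | C1C[C@]2(C)[C@](O)(C(C)[Se]C)CCC2=CC1=O
F2 | step 6 | 3α,9α-bis(trimethylsilyloxy)-4β,5β-dimethyl-10αH-decalin-8-one | C1C[C@]2(C)[C@@H](C)[C@H](O[Si](C)(C)C)CC[C@H]2[C@H](O[Si](C)(C)C)C1=O
F3 | step 6 | 3α,9α-dihydroxy-4β,5β-dimethyl-10αH-decalin-8-one | C1C[C@]2(C)[C@@H](C)[C@H](O)CC[C@H]2[C@H](O)C1=O
F4 | step 6 | 3α-angeloyloxy-9α-hydroxy-4β,5β-dimethyl-10αH-decalin-8-one | C1C[C@]2(C)[C@@H](C)[C@H](OC(=O)/C(C)=C\C)CC[C@H]2[C@H](O)C1=O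
F5 | step 8 | 3α-angeloyloxy-7α-(2-hydroxypropan-2-yl)-9α-[(E)-3-methylpent-2-enoyloxy]-4β,5β-dimethyl-10αH-decalin-8-one | CC(C)(O)[C@@H]1C[C@]2(C)[C@@H](C)[C@H](OC(=O)/C(C)=C\C)CC[C@H]2[C@H](OC(=O)/C=C(\C)CC)C1=O
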